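**Retrosynthetic overview**
1. No ring is built: both benzene rings are bought with all five bromines in place. The only strategic bond is the diaryl ether C–O bond, cut at the ring-B carbon that lies between C–OH and C–Br.
2. Ring A (oxygen donor): boronic acid 1 → borate 2 → 3,5-dibromo-2-methoxyphenol 3.
3. Ring B (carbon donor): 3,4,5-tribromophenol 4 → ortho-(mesityliodonio)phenolate 5. The two ortho positions of 4 are equivalent, so the position of the ether is fixed here.
4. Union: 3 + 5 → target 6 by a Rh-carbenoid formal O–H insertion with loss of iodomesitylene; the phenolate oxygen of 5 becomes the free OH.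

Assumption: 6 has no stereocentre or stable stereoaxis, so there is no configuration to set; 1 and 4 are bought as catalogue compounds.

**Step 1**
Reactants: 1 (3,5-dibromo-2-methoxyphenyl)boronic acid
Product: 3 3,5-dibromo-2-methoxyphenol, via aryl dihydrogen borate 2 (not isolated)
Conditions: 30% aq H2O2 (1.5 equiv), EtOH, 0 °C → rt
Reagents that add atoms: hydrogen peroxide OO
Why: Ipso-hydroxylation of an arylboronic acid: hydroperoxide adds to boron, the aryl group shifts from B to O to give borate 2, which hydrolyses in the same pot, and neutral peroxide leaves C–Br and OMe untouched (no stereocentre involved).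

**Step 2**
Reactants: 4 3,4,5-tribromophenol
Product: 5 3,4,5-tribromo-2-[(2,4,6-trimethylphenyl)iodonio]phenolate (inner salt; iodine on C2, between C–O⁻ and C–Br)
Conditions: MesI(OAc)2 (1.05 equiv), KOH (2.1 equiv), MeOH, −10 → 0 °C, dark; filter the precipitate, wash (cold MeOH, Et2O), dry in vacuo
Reagents that add atoms: 2,4,6-trimethyl(diacetoxyiodo)benzene, MesI(OAc)2, CC(=O)OI(OC(C)=O)c1c(C)cc(C)cc1C
Why: Electrophilic ortho-C–H iodanylation of a phenolate to an aryliodonium phenolate (iodonium ylide formation, established for para-blocked acidic phenols such as 4-nitrophenol, whose acidity 4 roughly matches): para is brominated and the two ortho carbons are equivalent, so only one inner salt can form, and it precipitates away from further oxidation (no stereocentre).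

**Step 3**
Reactants: 3 3,5-dibromo-2-methoxyphenol; 5 3,4,5-tribromo-2-[(2,4,6-trimethylphenyl)iodonio]phenolate
Product: 6 3,4,5-tribromo-2-(3,5-dibromo-2-methoxyphenoxy)phenol
Conditions: Rh2(esp)2 (1 mol%), 3 (2 equiv, excess recovered), 4 Å MS, CH2Cl2, 0 °C → rt, dark; 5 added in portions over 2 h
Reagents that add atoms: none
Why: Proposed new method: Rh(II)-catalysed formal O–H insertion (ipso-aryloxylation) of an ortho-iodonio phenolate with a phenol – 5 is the iodonium ylide of a cyclohexa-2,4-dienone, so Rh2(esp)2 should expel iodomesitylene to give a quinoid Rh-carbenoid (a 2-oxidoaryl cation equivalent) whose carbon is attacked by the OH oxygen of 3, and proton transfer with re-aromatisation gives the 2-aryloxyphenol with the new C–O bond exactly where iodine sat; the di-ortho-methyl mesityl group blocks the known thermal I→O aryl shift, the deactivated dibromo ring of 3 disfavours C–H insertion, and if 3 instead protonates 5, ligand coupling on iodine(III) would transfer the same electron-poor ring-B carbon to the same oxygen; closest known reaction type: Rh(II)-carbenoid O–H insertion of quinone diazides and of 1,3-dicarbonyl iodonium ylides into alcohols and phenols (no stereocentre is formed).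

**Compound list**
1 | (3,5-dibromo-2-methoxyphenyl)boronic acid | COc1c(B(O)O)cc(Br)cc1Br | starting material
2 | 3,5-dibromo-2-methoxyphenyl dihydrogen borate | COc1c(OB(O)O)cc(Br)cc1Br | intermediate
3 | 3,5-dibromo-2-methoxyphenol | COc1c(O)cc(Br)cc1Br | intermediate
4 | 3,4,5-tribromophenol | Oc1cc(Br)c(Br)c(Br)c1 | starting material
5 | 3,4,5-tribromo-2-[(2,4,6-trimethylphenyl)iodonio]phenolate | [O-]c1cc(Br)c(Br)c(Br)c1[I+]c1c(C)cc(C)cc1C | intermediate
6 | 3,4,5-tribromo-2-(3,5-dibromo-2-methoxyphenoxy)phenol | COc1c(Br)cc(Br)cc1Oc1c(O)cc(Br)c(Br)c1Br | target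

**Totals**
Total steps: 3. Longest linear sequence: 2 (4 → 5 → 6, or 1 → 3 → 6). Steps 2 and 3 are not telescoped because methanol and acetate from step 2 would themselves be captured by the carbenoid.

**Steps most likely to fail**

Step 3 (the new reaction; risks are slow carbenoid formation, ring contraction, or arylation of product 6). The fallback is the established diaryliodonium route to polybrominated diphenyl ethers. It sets out from 1 and comes back at 6.
- Boronic acid 1 is treated with PhI(OAc)2 and BF3·OEt2 (CH2Cl2, 0 °C, then aq NaBF4) to give (3,5-dibromo-2-methoxyphenyl)(phenyl)iodonium tetrafluoroborate F1.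
- Separately, commercial 2-(benzyloxy)phenol (Oc1ccccc1OCc1ccccc1) is tribrominated (Br2 3.1 equiv, NaOAc, AcOH, rt). Bromine enters para and ortho to OH and para to OBn, giving 6-(benzyloxy)-2,3,4-tribromophenol F2.
- Metal-free O-arylation of F2 with F1 (t-BuOK, THF, 40 °C) transfers the electron-poor ortho-methoxy ring in preference to phenyl and gives 1-(benzyloxy)-3,4,5-tribromo-2-(3,5-dibromo-2-methoxyphenoxy)benzene F3.
- BCl3 with pentamethylbenzene (CH2Cl2, −78 °C) removes the benzyl group without touching the aryl methyl ether or the C–Br bonds and gives 6.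

Step 2 (risks are oxidation of the phenolate to a bromoquinone, or no attack of the bulky iodine(III) electrophile next to bromine). The fallback installs iodine first as small I⁺ and raises it to iodine(III) afterwards. It sets out from 4 and comes back at 5.
- Ortho-iodination of 4 (NIS, cat. TsOH, MeCN, rt) gives 3,4,5-tribromo-2-iodophenol F4.
- Acetylation (Ac2O, pyridine) gives 3,4,5-tribromo-2-iodophenyl acetate F5.
- One-pot oxidation and arylation of mesitylene (mCPBA, TfOH, mesitylene, CH2Cl2, 0 °C → rt) gives (2-acetoxy-4,5,6-tribromophenyl)(2,4,6-trimethylphenyl)iodonium trifluoromethanesulfonate F6.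
- K2CO3 in MeOH at 0 °C cleaves the acetate, and the freed phenolate closes to inner salt 5.

Step 1 (least risky; possible protodeboronation or poor quality of 1). The fallback makes the C–O bond at copper instead of by peroxide migration and unveils the phenol without oxidant. It sets out from 1 and comes back at 3.
- Chan–Lam-type acyloxylation of 1 with benzoic acid (Cu(OTf)2, urea, EtOAc, 60 °C, air) gives 3,5-dibromo-2-methoxyphenyl benzoate F7.
- Saponification (NaOH, MeOH/H2O, then H3O⁺) gives 3.

**Further compounds**
F1 | step 3 | (3,5-dibromo-2-methoxyphenyl)(phenyl)iodonium tetrafluoroborate | COc1c([I+]c2ccccc2)cc(Br)cc1Br.F[B-](F)(F)F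
F2 | step 3 | 6-(benzyloxy)-2,3,4-tribromophenol | Oc1c(OCc2ccccc2)cc(Br)c(Br)c1Br
F3 | step 3 | 1-(benzyloxy)-3,4,5-tribromo-2-(3,5-dibromo-2-methoxyphenoxy)benzene | COc1c(Br)cc(Br)cc1Oc1c(OCc2ccccc2)cc(Br)c(Br)c1Br
F4 | step 2 | 3,4,5-tribromo-2-iodophenol | Oc1cc(Br)c(Br)c(Br)c1I
F5 | step 2 | 3,4,5-tribromo-2-iodophenyl acetate | CC(=O)Oc1cc(Br)c(Br)c(Br)c1I
F6 | step 2 | (2-acetoxy-4,5,6-tribromophenyl)(2,4,6-trimethylphenyl)iodonium trifluoromethanesulfonate | CC(=O)Oc1cc(Br)c(Br)c(Br)c1[I+]c1c(C)cc(C)cc1C.[O-]S(=O)(=O)C(F)(F)F
F7 | step 1 | 3,5-dibromo-2-methoxyphenyl benzoate | COc1c(OC(=O)c2ccccc2)cc(Br)cc1Br
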